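The ten-membered carbocycle (ring atoms C1–C10, germacrane numbering) is made through its C2–C3 bond, which is α to C1 (a ketone until late) and allylic to the C4=C5 alkene that later carries the epoxide. An acyclic chain, whose all-syn C6–C7–C8 triad comes from an Evans aldol and a Felkin-controlled allylation, is first closed to a twelve-membered allyl β-keto lactone. The key step then extrudes CO2 with zerovalent palladium and joins C2 to C3, contracting the ring by two atoms to the (E)-cyclodec-4-enone with the γ-lactone already in place. Reduction, α-methylenation, directed epoxidation and angeloylation finish the route.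

Key step: step 11

Remark: atoms are numbered as in germacranolides (ring C1–C10; lactone C11–C13 with the ring oxygen on C8; C14 the methylidene on C10; C15 the methyl on C4), and the target is read as 1S,4R,5R,6S,7R,8S; ring compounds are named on this skeleton.

Step 1
Reactants: 1 mono-tert-butyl succinate; 2 (S)-4-benzyl-1,3-oxazolidin-2-one
Product: 4 tert-butyl 4-[(4S)-4-benzyl-2-oxo-1,3-oxazolidin-3-yl]-4-oxobutanoate, via mixed pivalic anhydride 3 (not isolated)
Conditions: t-BuCOCl, Et3N, THF, −20 °C; then 2, LiCl, −20 °C → rt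
Reagents that add atoms: none
Why: N-acylation of the oxazolidinone by the mixed pivalic anhydride (LiCl/Et3N activation) is the standard chemoselective entry to an Evans imide, leaves the tert-butyl ester untouched and creates no stereocentre.

Step 2
Reactants: 4 tert-butyl 4-[(4S)-4-benzyl-2-oxo-1,3-oxazolidin-3-yl]-4-oxobutanoate; 5 3-methylbut-2-enal
Product: 7 tert-butyl (3S,4R)-3-{[(4S)-4-benzyl-2-oxo-1,3-oxazolidin-3-yl]carbonyl}-4-hydroxy-6-methylhept-5-enoate, via Z-boron enolate 6 (not isolated)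
Conditions: n-Bu2BOTf, i-Pr2NEt, CH2Cl2, 0 °C; 5, −78 → 0 °C; then pH 7 buffer, MeOH, 30% H2O2
Reagents that add atoms: none
Why: In this Evans syn-aldol reaction the Z-boron enolate adds to the enal through a chair Zimmerman–Traxler transition state on the face opposite the benzyl group, which should set C7 and C6 (syn) in the required absolute sense, while the tert-butyl ester resists premature lactonisation.

Step 3
Reactants: 7 tert-butyl (3S,4R)-3-{[(4S)-4-benzyl-2-oxo-1,3-oxazolidin-3-yl]carbonyl}-4-hydroxy-6-methylhept-5-enoate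
Product: 8 tert-butyl (3S,4R)-3-{[(4S)-4-benzyl-2-oxo-1,3-oxazolidin-3-yl]carbonyl}-4-[(tert-butyldimethylsilyl)oxy]-6-methylhept-5-enoate
Conditions: TBSOTf, 2,6-lutidine, CH2Cl2, −78 → 0 °C
Reagents that add atoms: tert-butyldimethylsilyl triflate CC(C)(C)[Si](C)(C)OS(=O)(=O)C(F)(F)F
Why: Silylation with the triflate and a hindered pyridine base avoids retro-aldol cleavage and installs a bulky, non-chelating ether on O6 that later favours Felkin control.

Step 4
Reactants: 8 tert-butyl (3S,4R)-3-{[(4S)-4-benzyl-2-oxo-1,3-oxazolidin-3-yl]carbonyl}-4-[(tert-butyldimethylsilyl)oxy]-6-methylhept-5-enoate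
Product: 9 tert-butyl (3R,4R)-4-[(tert-butyldimethylsilyl)oxy]-3-(hydroxymethyl)-6-methylhept-5-enoate
Conditions: LiBH4, MeOH (1 equiv), THF, 0 °C
Reagents that add atoms: none
Why: Reductive removal of the auxiliary with LiBH4 reduces the activated imide carbonyl (C8) much faster than the tert-butyl ester and does not touch C7.

Step 5
Reactants: 9 tert-butyl (3R,4R)-4-[(tert-butyldimethylsilyl)oxy]-3-(hydroxymethyl)-6-methylhept-5-enoate
Product: 10 tert-butyl (3S,4R)-4-[(tert-butyldimethylsilyl)oxy]-3-formyl-6-methylhept-5-enoate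
Conditions: Dess–Martin periodinane, NaHCO3, CH2Cl2, 0 °C → rt; used at once
Reagents that add atoms: none
Why: Buffered Dess–Martin oxidation gives the α-branched aldehyde under conditions that should not epimerise C7.

Step 6
Reactants: 10 tert-butyl (3S,4R)-4-[(tert-butyldimethylsilyl)oxy]-3-formyl-6-methylhept-5-enoate; 11 2-(bromomethyl)prop-2-enenitrile
Product: 12 tert-butyl (3R,4R)-4-[(tert-butyldimethylsilyl)oxy]-3-[(1S)-3-cyano-1-hydroxybut-3-en-1-yl]-6-methylhept-5-enoate
Conditions: Zn dust, THF/sat. aq NH4Cl, 0 °C → rt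
Reagents that add atoms: none
Why: This zinc-mediated Barbier allylation forms C8–C9 and brings in C10(=C14)–C1 in one operation, and Felkin–Anh attack anti to the bulky C6(OTBS) branch should give the 8S alcohol, syn to the C7 side chain (all-syn C6–C7–C8 triad).

Step 7
Reactants: 12 tert-butyl (3R,4R)-4-[(tert-butyldimethylsilyl)oxy]-3-[(1S)-3-cyano-1-hydroxybut-3-en-1-yl]-6-methylhept-5-enoate
Product: 14 2-{[(2S,3R)-3-{(1R)-1-[(tert-butyldimethylsilyl)oxy]-3-methylbut-2-en-1-yl}-5-oxooxolan-2-yl]methyl}prop-2-enenitrile, via γ-hydroxy acid 13 (not isolated)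
Conditions: 85% aq H3PO4, toluene, rt → 40 °C
Reagents that add atoms: none
Why: Aqueous phosphoric acid cleaves the tert-butyl ester selectively (silyl ether and nitrile should survive) and the freed γ-hydroxy acid lactonises in situ with retention at C8 to the trans-disubstituted γ-butyrolactone.

Step 8
Reactants: 14 2-{[(2S,3R)-3-{(1R)-1-[(tert-butyldimethylsilyl)oxy]-3-methylbut-2-en-1-yl}-5-oxooxolan-2-yl]methyl}prop-2-enenitrile
Product: 15 2-{[(2S,3R)-3-{(1R,2E)-1-[(tert-butyldimethylsilyl)oxy]-4-hydroxy-3-methylbut-2-en-1-yl}-5-oxooxolan-2-yl]methyl}prop-2-enenitrile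
Conditions: SeO2 (0.3 equiv), t-BuOOH, salicylic acid (cat.), CH2Cl2, rt
Reagents that add atoms: tert-butyl hydroperoxide CC(C)(C)OO
Why: Riley allylic oxidation (ene reaction then [2,3]-sigmatropic shift) acts at the more substituted terminus of the electron-rich alkene and oxidises the methyl group trans to the chain, which should give the E allylic alcohol (C3–OH) while the electron-poor acrylonitrile alkene stays inert.

Step 9
Reactants: 15 2-{[(2S,3R)-3-{(1R,2E)-1-[(tert-butyldimethylsilyl)oxy]-4-hydroxy-3-methylbut-2-en-1-yl}-5-oxooxolan-2-yl]methyl}prop-2-enenitrile; 16 tert-butyl bromoacetate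
Product: 18 tert-butyl 4-{[(2S,3R)-3-{(1R,2E)-1-[(tert-butyldimethylsilyl)oxy]-4-hydroxy-3-methylbut-2-en-1-yl}-5-oxooxolan-2-yl]methyl}-3-oxopent-4-enoate, via Blaise enamino ester 17 (not isolated)
Conditions: activated Zn, THF, reflux, slow addition of 16 (3 equiv); then 1 M aq HCl, THF, 0 °C
Reagents that add atoms: water O
Why: In this Blaise reaction the Reformatsky reagent adds 1,2 to the nitrile (one equivalent is consumed by the C3–OH), the lactone is inert to the zinc enolate, and mild acid hydrolysis of the enamino ester unveils C1 as the ketone of a tert-butyl β-keto ester.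

Step 10
Reactants: 18 tert-butyl 4-{[(2S,3R)-3-{(1R,2E)-1-[(tert-butyldimethylsilyl)oxy]-4-hydroxy-3-methylbut-2-en-1-yl}-5-oxooxolan-2-yl]methyl}-3-oxopent-4-enoate
Product: 20 twelve-membered allyl β-keto lactone (ring C2–C(=O)–O–C3–C4(Me)=C5–C6(OTBS)–C7–C8–C9–C10(=CH2)–C1(=O); 4E; 6R,7R,8S; 8,12-γ-lactone trans-fused on C7–C8), via acylketene 19 (not isolated)
Conditions: toluene, 110 °C, 1 mM (syringe-pump addition)
Reagents that add atoms: none
Why: Thermolysis of the tert-butyl β-keto ester releases tert-butanol and an acylketene that is trapped at high dilution by the primary allylic C3–OH (acylketene macrolactonisation), which should close the twelve-membered ring without activating agents or base.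

Step 11
Reactants: 20 twelve-membered allyl β-keto lactone
Product: 23 (4E,6R,7R,8S)-6-[(tert-butyldimethylsilyl)oxy]-1-oxo-13-norgermacra-4,10(14)-dien-12,8-olide, via σ-allylpalladium carboxylate 21 (not isolated), via palladium enolate 22 (not isolated)
Conditions: Pd(PPh3)4 (10 mol %), THF, 1 mM, rt → 50 °C
Reagents that add atoms: none
Why: Zerovalent palladium ionises the primary allylic C3–O bond of the twelve-membered lactone to a π-allylpalladium β-keto carboxylate, which loses CO2 to a tethered palladium enolate and collapses by C2–C3 bond formation with release of the catalyst. The closest known reaction type is the Tsuji–Saegusa decarboxylative allylation of allyl β-keto esters (palladium-catalysed Carroll reaction), run here within the ring so that loss of the C(=O)O unit turns the 12-membered lactone into the 10-membered carbocycle. The carbocycle is closed in the endo mode at the unsubstituted allyl terminus C3, so C4=C5 stays in the ring; the exo alternative at C5 would give an eight-membered ring bearing an isopropenyl group. No stereocentre is created, C6, C7 and C8 are untouched, and the E geometry of C4=C5 should carry over from 20 if the syn π-allyl intermediate is trapped before π–σ–π isomerisation. The step needs C3 over C5 regioselectivity and C-allylation over proton transfer or β-hydride loss; the first rests on the preference of palladium-bound allyls to be attacked at the primary terminus remote from the branched C6(OTBS) carbon, the second on the regiospecific, base-free generation of the C2 enolate next to its electrophile at high dilution.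

Step 12
Reactants: 23 (4E,6R,7R,8S)-6-[(tert-butyldimethylsilyl)oxy]-1-oxo-13-norgermacra-4,10(14)-dien-12,8-olide
Product: 24 (1S,4E,6R,7R,8S)-6-[(tert-butyldimethylsilyl)oxy]-1-hydroxy-13-norgermacra-4,10(14)-dien-12,8-olide
Conditions: (R)-tetrahydro-1-methyl-3,3-diphenyl-1H,3H-pyrrolo[1,2-c][1,3,2]oxazaborole (0.2 equiv), catecholborane, toluene, −78 °C
Reagents that add atoms: none
Why: In this Corey–Bakshi–Shibata reduction the enone carbonyl binds the (R)-oxazaborolidine with the 1-substituted vinyl group (C10) as the large substituent, so hydride should be delivered under reagent control to give the 1S allylic alcohol, and the lactone is not reduced at −78 °C.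

Step 13
Reactants: 24 (1S,4E,6R,7R,8S)-6-[(tert-butyldimethylsilyl)oxy]-1-hydroxy-13-norgermacra-4,10(14)-dien-12,8-olide
Product: 25 (1S,4E,6R,7R,8S)-1-[(tert-butyldiphenylsilyl)oxy]-6-[(tert-butyldimethylsilyl)oxy]-13-norgermacra-4,10(14)-dien-12,8-olide
Conditions: TBDPSCl, imidazole, DMF, rt
Reagents that add atoms: tert-butyldiphenylsilyl chloride CC(C)(C)[Si](Cl)(c1ccccc1)c1ccccc1
Why: Silylation with the acid-stable TBDPS group masks the C1 allylic alcohol so that it neither consumes base nor directs the later epoxidation, and it is orthogonal to the TBS ether on O6.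

Step 14
Reactants: 25 (1S,4E,6R,7R,8S)-1-[(tert-butyldiphenylsilyl)oxy]-6-[(tert-butyldimethylsilyl)oxy]-13-norgermacra-4,10(14)-dien-12,8-olide
Product: 28 (1S,4E,6R,7R,8S)-1-[(tert-butyldiphenylsilyl)oxy]-6-[(tert-butyldimethylsilyl)oxy]germacra-4,10(14),11(13)-trien-12,8-olide, via Mannich base 26 (not isolated), via trimethylammonium iodide 27 (not isolated)
Conditions: LiN(i-Pr)2, THF, −78 °C; CH2=NMe2+ I−, −78 °C → rt; then MeI, MeOH, rt; then NaHCO3, CH2Cl2/H2O
Reagents that add atoms: Eschenmoser's salt C=[N+](C)C.[I-]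
Why: In this α-methylenation the lithium enolate at C11 is trapped by Eschenmoser's salt (Mannich reaction) and exhaustive methylation followed by mild base induces Hofmann-type elimination to the exocyclic C11=C13 alkene, leaving C7 untouched.

Step 15
Reactants: 28 (1S,4E,6R,7R,8S)-1-[(tert-butyldiphenylsilyl)oxy]-6-[(tert-butyldimethylsilyl)oxy]germacra-4,10(14),11(13)-trien-12,8-olide
Product: 29 (1S,4E,6R,7S,8S)-1-[(tert-butyldiphenylsilyl)oxy]-6-hydroxygermacra-4,10(14),11(13)-trien-12,8-olide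
Conditions: HF·pyridine, pyridine, THF, 0 °C
Reagents that add atoms: none
Why: Selective desilylation with buffered HF·pyridine removes the secondary TBS ether far faster than the TBDPS ether and should not add to the α-methylene lactone (the C7 descriptor changes by priority only).

Step 16
Reactants: 29 (1S,4E,6R,7S,8S)-1-[(tert-butyldiphenylsilyl)oxy]-6-hydroxygermacra-4,10(14),11(13)-trien-12,8-olide
Product: 30 (1S,4R,5R,6S,7S,8S)-1-[(tert-butyldiphenylsilyl)oxy]-4,5-epoxy-6-hydroxygermacra-10(14),11(13)-dien-12,8-olide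
Conditions: VO(acac)2 (5 mol %), t-BuOOH, CH2Cl2, 0 °C
Reagents that add atoms: tert-butyl hydroperoxide CC(C)(C)OO
Why: In this hydroxyl-directed (Sharpless–Michaelson) epoxidation the vanadium alkyl peroxide bound to O6 delivers oxygen to C4=C5 on the face syn to O6 in the A(1,3)-minimised conformer, which is also the outer face of the E-cyclodecene, so the threo 4R,5R epoxide should form and the two other alkenes stay untouched.

Step 17
Reactants: 30 (1S,4R,5R,6S,7S,8S)-1-[(tert-butyldiphenylsilyl)oxy]-4,5-epoxy-6-hydroxygermacra-10(14),11(13)-dien-12,8-olide; 31 angelic acid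
Product: 33 (1S,4R,5R,6S,7R,8S)-6-(angeloyloxy)-1-[(tert-butyldiphenylsilyl)oxy]-4,5-epoxygermacra-10(14),11(13)-dien-12,8-olide, via mixed anhydride 32 (not isolated)
Conditions: 31, 2,4,6-trichlorobenzoyl chloride, Et3N, toluene, rt; then 30, 80 °C
Reagents that add atoms: none
Why: Yamaguchi esterification through the mixed anhydride acylates the hindered C6 alcohol without a nucleophilic amine catalyst, which should avoid Z-to-E isomerisation of the angelate.

Step 18
Reactants: 33 (1S,4R,5R,6S,7R,8S)-6-(angeloyloxy)-1-[(tert-butyldiphenylsilyl)oxy]-4,5-epoxygermacra-10(14),11(13)-dien-12,8-olide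
Product: 34 (1S,4R,5R,6S,7R,8S)-6-(angeloyloxy)-4,5-epoxy-1-hydroxygermacra-10(14),11(13)-dien-12,8-olide (CNP0104965.3)
Conditions: n-Bu4NF, AcOH, THF, 0 °C → rt
Reagents that add atoms: none
Why: Fluoride-mediated desilylation buffered with acetic acid should cleave the TBDPS ether without opening the epoxide, adding to the α-methylene lactone or cleaving the angelate.

Compound list
1 | mono-tert-butyl succinate | OC(=O)CCC(=O)OC(C)(C)C | starting material
2 | (S)-4-benzyl-1,3-oxazolidin-2-one | O=C1OC[C@H](Cc2ccccc2)N1 | starting material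
3 | mixed pivalic anhydride of 1 | CC(C)(C)OC(=O)CCC(=O)OC(=O)C(C)(C)C | intermediate (not isolated)
4 | tert-butyl 4-[(4S)-4-benzyl-2-oxo-1,3-oxazolidin-3-yl]-4-oxobutanoate | CC(C)(C)OC(=O)CCC(=O)N1C(=O)OC[C@@H]1Cc1ccccc1 | intermediate
5 | 3-methylbut-2-enal | CC(C)=CC=O | starting material
6 | Z-dibutylboron enolate of 4 | CCCCB(CCCC)O/C(=C\CC(=O)OC(C)(C)C)N1C(=O)OC[C@@H]1Cc1ccccc1 | intermediate (not isolated)
7 | tert-butyl (3S,4R)-3-{[(4S)-4-benzyl-2-oxo-1,3-oxazolidin-3-yl]carbonyl}-4-hydroxy-6-methylhept-5-enoate | CC(C)=C[C@@H](O)[C@H](CC(=O)OC(C)(C)C)C(=O)N1C(=O)OC[C@@H]1Cc1ccccc1 | intermediate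
8 | tert-butyl (3S,4R)-3-{[(4S)-4-benzyl-2-oxo-1,3-oxazolidin-3-yl]carbonyl}-4-[(tert-butyldimethylsilyl)oxy]-6-methylhept-5-enoate | CC(C)=C[C@@H](O[Si](C)(C)C(C)(C)C)[C@H](CC(=O)OC(C)(C)C)C(=O)N1C(=O)OC[C@@H]1Cc1ccccc1 | intermediate
9 | tert-butyl (3R,4R)-4-[(tert-butyldimethylsilyl)oxy]-3-(hydroxymethyl)-6-methylhept-5-enoate | CC(C)=C[C@@H](O[Si](C)(C)C(C)(C)C)[C@H](CC(=O)OC(C)(C)C)CO | intermediate
10 | tert-butyl (3S,4R)-4-[(tert-butyldimethylsilyl)oxy]-3-formyl-6-methylhept-5-enoate | CC(C)=C[C@@H](O[Si](C)(C)C(C)(C)C)[C@H](CC(=O)OC(C)(C)C)C=O | intermediate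
11 | 2-(bromomethyl)prop-2-enenitrile | C=C(CBr)C#N | starting material
12 | tert-butyl (3R,4R)-4-[(tert-butyldimethylsilyl)oxy]-3-[(1S)-3-cyano-1-hydroxybut-3-en-1-yl]-6-methylhept-5-enoate | CC(C)=C[C@@H](O[Si](C)(C)C(C)(C)C)[C@H](CC(=O)OC(C)(C)C)[C@@H](O)CC(=C)C#N | intermediate
13 | (3R,4R)-4-[(tert-butyldimethylsilyl)oxy]-3-[(1S)-3-cyano-1-hydroxybut-3-en-1-yl]-6-methylhept-5-enoic acid | CC(C)=C[C@@H](O[Si](C)(C)C(C)(C)C)[C@H](CC(=O)O)[C@@H](O)CC(=C)C#N | intermediate (not isolated)
14 | 2-{[(2S,3R)-3-{(1R)-1-[(tert-butyldimethylsilyl)oxy]-3-methylbut-2-en-1-yl}-5-oxooxolan-2-yl]methyl}prop-2-enenitrile | CC(C)=C[C@@H](O[Si](C)(C)C(C)(C)C)[C@@H]1CC(=O)O[C@H]1CC(=C)C#N | intermediate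
15 | 2-{[(2S,3R)-3-{(1R,2E)-1-[(tert-butyldimethylsilyl)oxy]-4-hydroxy-3-methylbut-2-en-1-yl}-5-oxooxolan-2-yl]methyl}prop-2-enenitrile | OC/C(C)=C/[C@@H](O[Si](C)(C)C(C)(C)C)[C@@H]1CC(=O)O[C@H]1CC(=C)C#N | intermediate
16 | tert-butyl bromoacetate | BrCC(=O)OC(C)(C)C | starting material
17 | tert-butyl (2Z)-3-amino-4-{[(2S,3R)-3-{(1R,2E)-1-[(tert-butyldimethylsilyl)oxy]-4-hydroxy-3-methylbut-2-en-1-yl}-5-oxooxolan-2-yl]methyl}penta-2,4-dienoate (present as its bromozinc salt) | OC/C(C)=C/[C@@H](O[Si](C)(C)C(C)(C)C)[C@@H]1CC(=O)O[C@H]1CC(=C)/C(N)=C/C(=O)OC(C)(C)C | intermediate (not isolated)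
18 | tert-butyl 4-{[(2S,3R)-3-{(1R,2E)-1-[(tert-butyldimethylsilyl)oxy]-4-hydroxy-3-methylbut-2-en-1-yl}-5-oxooxolan-2-yl]methyl}-3-oxopent-4-enoate | OC/C(C)=C/[C@@H](O[Si](C)(C)C(C)(C)C)[C@@H]1CC(=O)O[C@H]1CC(=C)C(=O)CC(=O)OC(C)(C)C | intermediate
19 | 4-{[(2S,3R)-3-{(1R,2E)-1-[(tert-butyldimethylsilyl)oxy]-4-hydroxy-3-methylbut-2-en-1-yl}-5-oxooxolan-2-yl]methyl}penta-1,4-diene-1,3-dione (acylketene) | OC/C(C)=C/[C@@H](O[Si](C)(C)C(C)(C)C)[C@@H]1CC(=O)O[C@H]1CC(=C)C(=O)C=C=O | intermediate (not isolated)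
20 | twelve-membered allyl β-keto lactone (ring C2–C(=O)–O–C3–C4(Me)=C5–C6(OTBS)–C7–C8–C9–C10(=CH2)–C1(=O); 4E; 6R,7R,8S; 8,12-γ-lactone trans-fused on C7–C8) | O=C1OC/C(C)=C/[C@@H](O[Si](C)(C)C(C)(C)C)[C@@H]2CC(=O)O[C@H]2CC(=C)C(=O)C1 | intermediate
21 | σ-allylpalladium β-keto carboxylate from ionisation of the C3–O bond of 20 (divalent palladium drawn η1 on C3 and on the carboxylate oxygen; phosphines omitted) | O=C1O[Pd]C/C(C)=C/[C@@H](O[Si](C)(C)C(C)(C)C)[C@@H]2CC(=O)O[C@H]2CC(=C)C(=O)C1 | intermediate (not isolated)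
22 | palladium enolate after loss of CO2 (divalent palladium drawn η1 on C3 and on the C1 enolate oxygen; phosphines omitted) | C=C1O[Pd]C/C(C)=C/[C@@H](O[Si](C)(C)C(C)(C)C)[C@@H]2CC(=O)O[C@H]2CC1=C | intermediate (not isolated)
23 | (4E,6R,7R,8S)-6-[(tert-butyldimethylsilyl)oxy]-1-oxo-13-norgermacra-4,10(14)-dien-12,8-olide | O=C1CC/C(C)=C/[C@@H](O[Si](C)(C)C(C)(C)C)[C@@H]2CC(=O)O[C@H]2CC1=C | intermediate
24 | (1S,4E,6R,7R,8S)-6-[(tert-butyldimethylsilyl)oxy]-1-hydroxy-13-norgermacra-4,10(14)-dien-12,8-olide | O[C@H]1CC/C(C)=C/[C@@H](O[Si](C)(C)C(C)(C)C)[C@@H]2CC(=O)O[C@H]2CC1=C | intermediate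
25 | (1S,4E,6R,7R,8S)-1-[(tert-butyldiphenylsilyl)oxy]-6-[(tert-butyldimethylsilyl)oxy]-13-norgermacra-4,10(14)-dien-12,8-olide | CC(C)(C)[Si](c3ccccc3)(c4ccccc4)O[C@H]1CC/C(C)=C/[C@@H](O[Si](C)(C)C(C)(C)C)[C@@H]2CC(=O)O[C@H]2CC1=C | intermediate
26 | 13-(dimethylamino)-11,13-dihydro derivative of 28 (Mannich base; C11 epimers, inconsequential) | CC(C)(C)[Si](c3ccccc3)(c4ccccc4)O[C@H]1CC/C(C)=C/[C@@H](O[Si](C)(C)C(C)(C)C)[C@@H]2C(CN(C)C)C(=O)O[C@H]2CC1=C | intermediate (not isolated)
27 | 13-(trimethylammonio)-11,13-dihydro derivative of 28, iodide (C11 epimers) | CC(C)(C)[Si](c3ccccc3)(c4ccccc4)O[C@H]1CC/C(C)=C/[C@@H](O[Si](C)(C)C(C)(C)C)[C@@H]2C(C[N+](C)(C)C)C(=O)O[C@H]2CC1=C.[I-] | intermediate (not isolated)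
28 | (1S,4E,6R,7R,8S)-1-[(tert-butyldiphenylsilyl)oxy]-6-[(tert-butyldimethylsilyl)oxy]germacra-4,10(14),11(13)-trien-12,8-olide | CC(C)(C)[Si](c3ccccc3)(c4ccccc4)O[C@H]1CC/C(C)=C/[C@@H](O[Si](C)(C)C(C)(C)C)[C@@H]2C(=C)C(=O)O[C@H]2CC1=C | intermediate
29 | (1S,4E,6R,7S,8S)-1-[(tert-butyldiphenylsilyl)oxy]-6-hydroxygermacra-4,10(14),11(13)-trien-12,8-olide | CC(C)(C)[Si](c3ccccc3)(c4ccccc4)O[C@H]1CC/C(C)=C/[C@@H](O)[C@@H]2C(=C)C(=O)O[C@H]2CC1=C | intermediate
30 | (1S,4R,5R,6S,7S,8S)-1-[(tert-butyldiphenylsilyl)oxy]-4,5-epoxy-6-hydroxygermacra-10(14),11(13)-dien-12,8-olide | C=C1C(=O)O[C@H]2CC(=C)[C@@H](O[Si](c3ccccc3)(c4ccccc4)C(C)(C)C)CC[C@@]5(C)O[C@@H]5[C@@H](O)[C@H]12 | intermediate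
31 | angelic acid ((Z)-2-methylbut-2-enoic acid) | C/C=C(/C)C(=O)O | starting material
32 | angelic 2,4,6-trichlorobenzoic anhydride | C/C=C(/C)C(=O)OC(=O)c1c(Cl)cc(Cl)cc1Cl | intermediate (not isolated)
33 | (1S,4R,5R,6S,7R,8S)-6-(angeloyloxy)-1-[(tert-butyldiphenylsilyl)oxy]-4,5-epoxygermacra-10(14),11(13)-dien-12,8-olide | C=C1C(=O)O[C@H]2CC(=C)[C@@H](O[Si](c3ccccc3)(c4ccccc4)C(C)(C)C)CC[C@@]5(C)O[C@@H]5[C@@H](OC(=O)/C(C)=C\C)[C@H]12 | intermediate
34 | (1S,4R,5R,6S,7R,8S)-6-(angeloyloxy)-4,5-epoxy-1-hydroxygermacra-10(14),11(13)-dien-12,8-olide (CNP0104965.3) | C=C1C(=O)O[C@H]2CC(=C)[C@@H](O)CC[C@@]3(C)O[C@@H]3[C@@H](OC(=O)/C(C)=C\C)[C@H]12 | target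

Total step count: 18
Longest linear sequence: 18 steps (1 and 2 to 34; all other building blocks are commercial)

Steps most likely to fail

Step 11. The palladium enolate may be lost to proton transfer or β-hydride elimination from the allyl unit, attack may go to the internal terminus C5 (eight-membered ring), syn–anti isomerisation of the allyl unit may erode the E geometry, and crossover between molecules may give oligomers. Fallback, setting out from 20: deprotonation with NaH (THF, 0 °C) gives the sodium enolate of the macrolactone F1, and Pd(PPh3)4 then effects the palladium-catalysed Carroll-type 1,3-shift in the enolate manifold. Here the soft, stabilised β-keto ester enolate alkylates the allyl terminus C3 before any decarboxylation, the lactone-to-carbocycle isomerisation mode. Acidification gives the ring-contracted ten-membered β-keto acid F2 (carboxyl on C2), which should lose CO2 on gentle warming and rejoin the route at 23.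

Step 9. The zinc enolate may add in conjugate fashion to the acrylonitrile instead of to the nitrile carbon, and the vinyl ketone β-keto ester may polymerise during hydrolysis. Fallback, setting out from 10, in which C1 enters as carbon monoxide instead of as a nitrile:
- Barbier 2-bromoallylation with 2,3-dibromopropene and In powder (THF/H2O) gives the bromoalkene alcohol F3.
- 85% aq H3PO4 gives the bromoalkene lactone F4.
- SeO2/t-BuOOH gives the allylic alcohol F5.
- Carbonylative coupling of the vinyl bromide with potassium mono-tert-butyl malonate (CO 1 atm, Pd(OAc)2, Xantphos, MgCl2, Et3N, THF) gives the acyl malonate half-ester F6, which decarboxylates in the flask and rejoins the route at 18.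

Step 6. Poor facial selectivity at C8 is possible, because the 1,3-anti preference of the β-silyloxy aldehyde opposes Felkin control. Fallback, setting out from 10 and using the wrong epimer productively: the 8R alcohol F7 is mesylated (MsCl, Et3N, CH2Cl2) to the mesylate F8, 85% aq H3PO4 removes the tert-butyl ester to give the mesyloxy acid F9, and Cs2CO3 in DMF closes the γ-lactone by intramolecular SN2 displacement with inversion at C8, rejoining the route at 14.

Further compounds
F1 | step 11 | sodium enolate (C1–O, C2) of macrolactone 20 | O=C1OC/C(C)=C/[C@@H](O[Si](C)(C)C(C)(C)C)[C@@H]2CC(=O)O[C@H]2CC(=C)C([O-])=C1.[Na+]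
F2 | step 11 | (4E,6R,7R,8S)-6-[(tert-butyldimethylsilyl)oxy]-1-oxo-13-norgermacra-4,10(14)-dien-12,8-olide-2-carboxylic acid (C2 epimers) | O=C1C(C(=O)O)C/C(C)=C/[C@@H](O[Si](C)(C)C(C)(C)C)[C@@H]2CC(=O)O[C@H]2CC1=C
F3 | step 9 | tert-butyl (3R,4R)-3-[(1S)-3-bromo-1-hydroxybut-3-en-1-yl]-4-[(tert-butyldimethylsilyl)oxy]-6-methylhept-5-enoate | CC(C)=C[C@@H](O[Si](C)(C)C(C)(C)C)[C@H](CC(=O)OC(C)(C)C)[C@@H](O)CC(Br)=C
F4 | step 9 | (4R,5S)-5-(2-bromoprop-2-en-1-yl)-4-{(1R)-1-[(tert-butyldimethylsilyl)oxy]-3-methylbut-2-en-1-yl}oxolan-2-one | CC(C)=C[C@@H](O[Si](C)(C)C(C)(C)C)[C@@H]1CC(=O)O[C@H]1CC(Br)=C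
F5 | step 9 | (4R,5S)-5-(2-bromoprop-2-en-1-yl)-4-{(1R,2E)-1-[(tert-butyldimethylsilyl)oxy]-4-hydroxy-3-methylbut-2-en-1-yl}oxolan-2-one | OC/C(C)=C/[C@@H](O[Si](C)(C)C(C)(C)C)[C@@H]1CC(=O)O[C@H]1CC(Br)=C
F6 | step 9 | 2-(tert-butoxycarbonyl) derivative of the β-keto acid of 18 (acyl malonate half-ester) | OC/C(C)=C/[C@@H](O[Si](C)(C)C(C)(C)C)[C@@H]1CC(=O)O[C@H]1CC(=C)C(=O)C(C(=O)O)C(=O)OC(C)(C)C
F7 | step 6 | tert-butyl (3R,4R)-4-[(tert-butyldimethylsilyl)oxy]-3-[(1R)-3-cyano-1-hydroxybut-3-en-1-yl]-6-methylhept-5-enoate | CC(C)=C[C@@H](O[Si](C)(C)C(C)(C)C)[C@H](CC(=O)OC(C)(C)C)[C@H](O)CC(=C)C#N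
F8 | step 6 | methanesulfonate of F7 at the C8 hydroxyl | CC(C)=C[C@@H](O[Si](C)(C)C(C)(C)C)[C@H](CC(=O)OC(C)(C)C)[C@H](OS(C)(=O)=O)CC(=C)C#N
F9 | step 6 | carboxylic acid from F8 (tert-butyl ester removed) | CC(C)=C[C@@H](O[Si](C)(C)C(C)(C)C)[C@H](CC(=O)O)[C@H](OS(C)(=O)=O)CC(=C)C#N
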